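**Retrosynthetic overview**

- The strategy rests on C2 of the chroman: with its methyl, O1, ring carbon C3 and side-chain carbon C1' it has the carbon–oxygen skeleton of 2-methylglycidol, so the only quaternary stereocentre can be bought.
- Ring A (C4a to C8a) is bought with the C8 methyl and the C6 oxygen in place; only the dihydropyran ring B is formed, late, by cutting O1–C8a (palladium-catalysed aryl ether closure).
- C3–C4 and C1'–C2' are cut together at (S)-2-methylglycidyl tosylate, which joins a benzylic Grignard reagent and the side-chain Grignard reagent in one pot.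
- The benzylic reagent comes from symmetric 4-bromo-3,5-dimethylanisole; the side chain C2' to C13' comes from (R)-citronellyl bromide and (S)-3-bromo-2-methylpropan-1-ol (C5'–C6' coupling, then one-carbon homologation for C2').
- The last step frees the C6 phenol.

Key step: step 8

Remark on the chemistry: (S)-2-methylglycidyl tosylate is taken as a purchased single enantiomer; magnesium alkoxides and the sodium phenoxide that are only protonated on work-up are not numbered.

**Route**

Step 1
Reactants: 1 (R)-citronellyl bromide; 2 (S)-3-bromo-2-methylpropan-1-ol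
Product: 5 (2R,6S)-2,6,10-trimethylundec-9-en-1-ol, via (R)-citronellylmagnesium bromide 3 (not isolated), via chloromagnesium (S)-3-bromo-2-methylpropan-1-olate 4 (not isolated)
Conditions: 2, MeMgCl (1.0 equiv), THF, −40 °C; Li2CuCl4 (3 mol %), NMP (4 equiv); then 3 (1.4 equiv, from 1 and Mg turnings, THF, 40 °C) at −20 °C → rt; H2O work-up
Reagents that add atoms: none
Why: Kochi–Tamura copper-catalysed cross-coupling, in which the cuprate from 3 displaces the primary bromide of 4 (the hydroxyl is masked as its magnesium alkoxide, so no chiral Grignard reagent is lost to protonation); neither reacting carbon is stereogenic, so both stereocentres are carried unchanged from 1 and 2.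

Step 2
Reactants: 5 (2R,6S)-2,6,10-trimethylundec-9-en-1-ol
Product: 6 (2R,6S)-1-bromo-2,6,10-trimethylundec-9-ene
Conditions: CBr4 (1.2 equiv), PPh3 (1.25 equiv), CH2Cl2, 0 °C → rt
Reagents that add atoms: CBr4 (tetrabromomethane), BrC(Br)(Br)Br
Why: Appel reaction, in which bromide displaces the alkoxyphosphonium group at the primary carbon under neutral conditions that leave the trisubstituted olefin and the neighbouring stereocentre alone.

Step 3
Reactants: 6 (2R,6S)-1-bromo-2,6,10-trimethylundec-9-ene
Product: 8 (3R,7S)-3,7,11-trimethyldodec-10-en-1-ol, via [(2R,6S)-2,6,10-trimethylundec-9-enyl]magnesium bromide 7 (not isolated)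
Conditions: Mg turnings, I2 (cat.), THF, 50 °C; then dry (CH2O)n (3 equiv), 0 → 50 °C; H2O work-up
Reagents that add atoms: paraformaldehyde (formaldehyde unit), C=O
Why: Grignard addition to formaldehyde released from paraformaldehyde adds the single carbon C2'; the magnesium-bearing carbon is not stereogenic, so the adjacent C4' centre is untouched.

Step 4
Reactants: 8 (3R,7S)-3,7,11-trimethyldodec-10-en-1-ol
Product: 9 (3R,7S)-1-bromo-3,7,11-trimethyldodec-10-ene
Conditions: CBr4 (1.2 equiv), PPh3 (1.25 equiv), CH2Cl2, 0 °C → rt
Reagents that add atoms: CBr4 (tetrabromomethane), BrC(Br)(Br)Br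
Why: Appel reaction on an unhindered primary alcohol, neutral and compatible with the olefin.

Step 5
Reactants: 10 4-bromo-3,5-dimethylanisole
Product: 11 2-bromo-1-(bromomethyl)-5-methoxy-3-methylbenzene
Conditions: NBS (1.0 equiv), AIBN (5 mol %), PhCF3, 85 °C
Reagents that add atoms: NBS (N-bromosuccinimide), O=C1CCC(=O)N1Br
Why: Wohl–Ziegler benzylic bromination; the two methyl groups of 10 are related by symmetry, so only one monobromide is possible, and a non-polar medium with a radical initiator favours the benzylic chain over ring bromination.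

Step 6
Reactants: 11 2-bromo-1-(bromomethyl)-5-methoxy-3-methylbenzene
Product: 12 (2-bromo-5-methoxy-3-methylbenzyl)magnesium bromide (titrated Et2O solution, used directly)
Conditions: Mg turnings (3 equiv), Et2O, 0 °C, slow addition of 11 (0.2 M)
Reagents that add atoms: magnesium, [Mg]
Why: Grignard formation by insertion of magnesium into the benzylic C–Br bond, which is far faster than insertion into the aryl C–Br bond; cold, dilute addition onto excess metal suppresses Wurtz homocoupling, and ortho-bromobenzyl Grignard reagents are stable reagents of this kind.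

Step 7
Reactants: 9 (3R,7S)-1-bromo-3,7,11-trimethyldodec-10-ene
Product: 13 [(3R,7S)-3,7,11-trimethyldodec-10-enyl]magnesium bromide (titrated THF solution, used directly)
Conditions: Mg turnings, I2 (cat.), THF, 45 °C
Reagents that add atoms: magnesium, [Mg]
Why: Standard Grignard formation from a primary alkyl bromide; the remote olefin and the stereocentres, none of them on the metallated carbon, are not involved.

Step 8
Reactants: 12 (2-bromo-5-methoxy-3-methylbenzyl)magnesium bromide; 13 [(3R,7S)-3,7,11-trimethyldodec-10-enyl]magnesium bromide; 14 (S)-2-methylglycidyl tosylate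
Product: 17 (3R,7R,11S)-1-(2-bromo-5-methoxy-3-methylphenyl)-3,7,11,15-tetramethylhexadec-14-en-3-ol, via bromomagnesium tosyloxy alkoxide 15 (not isolated), via (S)-oxirane 16 (not isolated)
Conditions: 14, CuI (10 mol %), THF, −40 °C; 12 (1.05 equiv, Et2O) dropwise, −40 → −20 °C; then 13 (1.2 equiv, THF), −20 → 40 °C; H2O quench
Reagents that add atoms: none
Why: This is a copper-catalysed Grignard opening of an epoxide run as a one-pot double opening of a glycidyl sulfonate: the benzylcopper species from 12 and CuI attacks the unsubstituted epoxide CH2 of 14 in an SN2 step, forming C3–C4 and alkoxide 15 while the CH2OTs group stays intact. On warming, the alkoxide of 15 displaces tosylate in a 3-exo-tet closure to the 2,2-disubstituted oxirane 16, whose CH2 is opened by the copper species from 13 to form C1'–C2' (direct copper-catalysed displacement of the tosylate by 13 would give the same product). The closest known reaction type is the copper-catalysed opening of glycidyl tosylates by Grignard reagents with re-formation of the epoxide in the same flask and a second opening. No ring of the target is closed (the oxirane of 16 is transient) and no stereocentre is created: C2 keeps all four of its bonds throughout, so its configuration is that of 14, and C4' and C8' arrive unchanged in 13. The selectivity needed is chemoselectivity of the first reagent for the epoxide CH2 over the CH2OTs carbon, secured by the neopentyl position of the sulfonate next to quaternary C2, by monovalent copper catalysis, and by adding only 1.05 equiv of 12 at −40 °C so that none is left when 16 forms; this order decides which fragment ends at C3 and which at C1', and hence the sense at C2.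

Step 9
Reactants: 17 (3R,7R,11S)-1-(2-bromo-5-methoxy-3-methylphenyl)-3,7,11,15-tetramethylhexadec-14-en-3-ol
Product: 18 (2R)-6-methoxy-2,8-dimethyl-2-[(4R,8S)-4,8,12-trimethyltridec-11-en-1-yl]chromane
Conditions: Pd(OAc)2 (5 mol %), rac-2-(di-tert-butylphosphino)-1,1'-binaphthyl (6 mol %), Cs2CO3 (1.5 equiv), toluene, 80 °C
Reagents that add atoms: none
Why: Buchwald–Hartwig-type intramolecular C–O coupling, in which zerovalent palladium inserts into C8a–Br, the tertiary alkoxide (no hydrogen on the carbinol carbon, hence no beta-hydride elimination) binds, and reductive elimination from the bulky phosphine complex closes ring B; the C2–O bond is never broken, so C2 is retained.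

Step 10
Reactants: 18 (2R)-6-methoxy-2,8-dimethyl-2-[(4R,8S)-4,8,12-trimethyltridec-11-en-1-yl]chromane
Product: 19 (2R)-2,8-dimethyl-2-[(4R,8S)-4,8,12-trimethyltridec-11-en-1-yl]chroman-6-ol (target, CNP0221369.1)
Conditions: NaSEt (5 equiv), degassed DMF, 130 °C; then 1 M HCl
Reagents that add atoms: none
Why: SN2 demethylation of the aryl methyl ether by ethanethiolate in a dipolar aprotic solvent; the O1–C2 ether is tertiary and cannot be attacked in this way, and thiolate leaves the isolated olefin alone.

**Compound list**

1 | (R)-citronellyl bromide, (R)-8-bromo-2,6-dimethyloct-2-ene | CC(C)=CCC[C@@H](C)CCBr | starting material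
2 | (S)-3-bromo-2-methylpropan-1-ol | BrC[C@@H](C)CO | starting material
3 | (R)-citronellylmagnesium bromide | CC(C)=CCC[C@@H](C)CC[Mg]Br | intermediate
4 | chloromagnesium (S)-3-bromo-2-methylpropan-1-olate | BrC[C@@H](C)CO[Mg]Cl | intermediate
5 | (2R,6S)-2,6,10-trimethylundec-9-en-1-ol | CC(C)=CCC[C@@H](C)CCC[C@@H](C)CO | intermediate
6 | (2R,6S)-1-bromo-2,6,10-trimethylundec-9-ene | CC(C)=CCC[C@@H](C)CCC[C@@H](C)CBr | intermediate
7 | [(2R,6S)-2,6,10-trimethylundec-9-enyl]magnesium bromide | CC(C)=CCC[C@@H](C)CCC[C@@H](C)C[Mg]Br | intermediate
8 | (3R,7S)-3,7,11-trimethyldodec-10-en-1-ol | CC(C)=CCC[C@@H](C)CCC[C@@H](C)CCO | intermediate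
9 | (3R,7S)-1-bromo-3,7,11-trimethyldodec-10-ene | CC(C)=CCC[C@@H](C)CCC[C@@H](C)CCBr | intermediate
10 | 4-bromo-3,5-dimethylanisole | COc1cc(C)c(Br)c(C)c1 | starting material
11 | 2-bromo-1-(bromomethyl)-5-methoxy-3-methylbenzene | COc1cc(C)c(Br)c(CBr)c1 | intermediate
12 | (2-bromo-5-methoxy-3-methylbenzyl)magnesium bromide | COc1cc(C)c(Br)c(C[Mg]Br)c1 | intermediate
13 | [(3R,7S)-3,7,11-trimethyldodec-10-enyl]magnesium bromide | CC(C)=CCC[C@@H](C)CCC[C@@H](C)CC[Mg]Br | intermediate
14 | (S)-2-methylglycidyl tosylate | Cc1ccc(cc1)S(=O)(=O)OC[C@]1(C)CO1 | starting material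
15 | bromomagnesium (S)-4-(2-bromo-5-methoxy-3-methylphenyl)-2-methyl-1-(tosyloxy)butan-2-olate | Cc1ccc(cc1)S(=O)(=O)OC[C@](O[Mg]Br)(C)CCc1cc(OC)cc(C)c1Br | intermediate
16 | (S)-2-[2-(2-bromo-5-methoxy-3-methylphenyl)ethyl]-2-methyloxirane | C[C@]1(CCc2cc(OC)cc(C)c2Br)CO1 | intermediate
17 | (3R,7R,11S)-1-(2-bromo-5-methoxy-3-methylphenyl)-3,7,11,15-tetramethylhexadec-14-en-3-ol | CC(C)=CCC[C@@H](C)CCC[C@@H](C)CCC[C@](O)(C)CCc1cc(OC)cc(C)c1Br | intermediate
18 | (2R)-6-methoxy-2,8-dimethyl-2-[(4R,8S)-4,8,12-trimethyltridec-11-en-1-yl]chromane | CC(C)=CCC[C@@H](C)CCC[C@@H](C)CCC[C@]1(C)CCc2cc(OC)cc(C)c2O1 | intermediate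
19 | (2R)-2,8-dimethyl-2-[(4R,8S)-4,8,12-trimethyltridec-11-en-1-yl]chroman-6-ol | CC(C)=CCC[C@@H](C)CCC[C@@H](C)CCC[C@]1(C)CCc2cc(O)cc(C)c2O1 | target

**Step count**

Total: 10 steps. Longest linear sequence: 8 steps (steps 1, 2, 3, 4, 7, 8, 9, 10).

**Steps most likely to fail**

Step 8. The magnesium alkoxide may close to the oxirane too early, while benzylic reagent is still present, so that a second benzyl group is added. It may also close too slowly. The 2,2-disubstituted oxirane may rearrange under magnesium halide to an aldehyde that then consumes Grignard reagent. The fallback sets out from 12 and 14 and comes back at 17, taking the one-pot process apart into separate operations. Compound 14 is opened with 12 and CuI (10 mol %) in THF/Et2O at −40 °C and quenched cold, and (S)-4-(2-bromo-5-methoxy-3-methylphenyl)-2-hydroxy-2-methylbutyl 4-methylbenzenesulfonate F1 is isolated. K2CO3 in MeOH at rt closes it to oxirane 16, which is now purified and free of magnesium salts. Oxirane 16 is then opened with 13 and CuI (10 mol %) in THF at −30 °C to give 17.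

Step 9. Oxidative addition into the electron-rich C–Br bond flanked by two ortho substituents may be slow, so that hydrodebromination or catalyst decay overtakes ring closure. The fallback sets out from 17 and comes back at 18, moving the closure to a more reactive halide and to copper. Compound 17 is treated with t-BuLi (3.1 equiv, THF, −78 °C; one equivalent for the hydroxyl, two for the exchange) and then 1,2-diiodoethane. This should give (3R,7R,11S)-1-(2-iodo-5-methoxy-3-methylphenyl)-3,7,11,15-tetramethylhexadec-14-en-3-ol F2. An Ullmann-type etherification (CuI 10 mol %, 3,4,7,8-tetramethyl-1,10-phenanthroline 20 mol %, Cs2CO3, toluene, 110 °C) should then close ring B to 18, again without touching the C2–O bond.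

Step 1. Substitution at the beta-branched bromide of the alkoxide may be sluggish, so that homocoupling and reduction of the citronellyl reagent dominate. The fallback sets out from 2 (with 1) and comes back at 5, reversing the roles of the two partners. Compound 2 is silylated (TBSCl, imidazole, DMF) to (S)-(3-bromo-2-methylpropoxy)(tert-butyl)dimethylsilane F3. Magnesium in THF converts it into [(S)-3-(tert-butyldimethylsilyloxy)-2-methylpropyl]magnesium bromide F4. This couples under Li2CuCl4 catalysis (3 mol %, THF, −10 °C → rt) with 1, now an unbranched primary electrophile, to give tert-butyldimethyl{[(2R,6S)-2,6,10-trimethylundec-9-en-1-yl]oxy}silane F5. TBAF in THF then frees 5.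

**Further compounds**

F1 | step 8 | (S)-4-(2-bromo-5-methoxy-3-methylphenyl)-2-hydroxy-2-methylbutyl 4-methylbenzenesulfonate | Cc1ccc(cc1)S(=O)(=O)OC[C@](O)(C)CCc1cc(OC)cc(C)c1Br
F2 | step 9 | (3R,7R,11S)-1-(2-iodo-5-methoxy-3-methylphenyl)-3,7,11,15-tetramethylhexadec-14-en-3-ol | CC(C)=CCC[C@@H](C)CCC[C@@H](C)CCC[C@](O)(C)CCc1cc(OC)cc(C)c1I
F3 | step 1 | (S)-(3-bromo-2-methylpropoxy)(tert-butyl)dimethylsilane | BrC[C@@H](C)CO[Si](C)(C)C(C)(C)C
F4 | step 1 | [(S)-3-(tert-butyldimethylsilyloxy)-2-methylpropyl]magnesium bromide | Br[Mg]C[C@@H](C)CO[Si](C)(C)C(C)(C)C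
F5 | step 1 | tert-butyldimethyl{[(2R,6S)-2,6,10-trimethylundec-9-en-1-yl]oxy}silane | CC(C)=CCC[C@@H](C)CCC[C@@H](C)CO[Si](C)(C)C(C)(C)C
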